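**Retrosynthetic overview**
1. The quinone is unmasked last by oxidative demethylation of a 1,4-dimethoxyarene; before that, desilylation and lactonisation of an open-chain δ-silyloxy (Z)-enoate closes the δ-lactone, the only ring built in the route (the arene ring is bought).
2. The open-chain ester is cut at the C5'–C6' bond, CH2–CH= (side chain numbered C1' at the ring-bound CH2 to C16' at the isopropenyl CH2), into an (E)-alkenyl iodide and a redox-active ester. They are joined by Ni-catalysed decarboxylative alkenylation during which a cyclopropane opens.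
3. Enabling feature: in the unit C5'H2–C4'H2–C3'(CH3)=C2'H, C5' is homoallylic to the 2'E alkene. This is the ring-opened form of a 1-methylcyclopropylcarbinyl radical centred on C2', so C3', C4' and C5' are carried as a cyclopropane (a temporary ring) whose strain release creates the C5' radical and the alkene in one event.
4. Arene half: 4-methoxy-2-methylphenol → benzylic bromide → alkylation of the dianion of 2-(1-methylcyclopropyl)acetic acid → N-hydroxyphthalimide ester.
5. Lactone half: Negishi carboalumination (6'E vinyl iodide), CBS reduction (14'R), Still–Gennari olefination (10'Z).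

Key step: step 16

Remark: 2-(1-methylcyclopropyl)acetic acid and methyl bis(2,2,2-trifluoroethyl)phosphonoacetate are taken to be catalogue compounds.

**Route**

Step 1
Reactants: 1 4-methoxy-2-methylphenol
Product: 2 2-hydroxy-5-methoxy-3-methylbenzaldehyde
Conditions: MgCl2, Et3N, (CH2O)n, MeCN, reflux
Reagents that add atoms: paraformaldehyde (formaldehyde unit), C=O
Why: Casnati–Skattebøl ortho-formylation: the magnesium phenoxide directs formaldehyde to the only free ortho position, and a second formaldehyde oxidises the benzylic alkoxide to the aldehyde.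

Step 2
Reactants: 2 2-hydroxy-5-methoxy-3-methylbenzaldehyde
Product: 3 2,5-dimethoxy-3-methylbenzaldehyde
Conditions: MeI, K2CO3, DMF, rt
Reagents that add atoms: iodomethane, CI
Why: Williamson O-methylation of the phenol.

Step 3
Reactants: 3 2,5-dimethoxy-3-methylbenzaldehyde
Product: 4 (2,5-dimethoxy-3-methylphenyl)methanol
Conditions: NaBH4, MeOH, 0 °C
Reagents that add atoms: none
Why: Borohydride reduction of an aryl aldehyde.

Step 4
Reactants: 4 (2,5-dimethoxy-3-methylphenyl)methanol
Product: 5 1-(bromomethyl)-2,5-dimethoxy-3-methylbenzene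
Conditions: PBr3, Et2O, 0 °C
Reagents that add atoms: phosphorus tribromide, BrP(Br)Br
Why: Conversion of a primary benzylic alcohol into the bromide by SN2 displacement on the phosphite ester.

Step 5
Reactants: 5 1-(bromomethyl)-2,5-dimethoxy-3-methylbenzene; 6 2-(1-methylcyclopropyl)acetic acid
Product: 7 rac-3-(2,5-dimethoxy-3-methylphenyl)-2-(1-methylcyclopropyl)propanoic acid
Conditions: 6, LDA (2.2 equiv, commercial solution), THF/DMPU, 0 °C; then 5, −78 °C → rt; aq. HCl
Reagents that add atoms: none
Why: Alkylation of a carboxylic acid dianion (enediolate) with a reactive benzylic bromide; the new stereocentre is made racemic on purpose because it is erased in step 16.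

Step 6
Reactants: 7 rac-3-(2,5-dimethoxy-3-methylphenyl)-2-(1-methylcyclopropyl)propanoic acid
Product: 8 1,3-dioxoisoindolin-2-yl rac-3-(2,5-dimethoxy-3-methylphenyl)-2-(1-methylcyclopropyl)propanoate
Conditions: N-hydroxyphthalimide, DIC, DMAP (cat.), CH2Cl2, rt
Reagents that add atoms: N-hydroxyphthalimide, O=C1c2ccccc2C(=O)N1O
Why: Carbodiimide (Steglich-type) esterification giving the redox-active ester.

Step 7
Reactants: 9 pent-4-yn-1-ol
Product: 11 (E)-5-iodo-4-methylpent-4-en-1-ol, via alkenylalane 10 (not isolated)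
Conditions: Me3Al (3 equiv), Cp2ZrCl2 (0.25 equiv), CH2Cl2, 0 °C → rt; then I2, THF, −30 → 0 °C; aq. K2CO3 work-up
Reagents that add atoms: trimethylaluminium, C[Al](C)C; iodine, II
Why: Negishi Zr-catalysed carboalumination: syn addition of Me–Al across the terminal alkyne puts the methyl group on the internal carbon, and iodinolysis of the C–Al bond with retention fixes the 6'E alkene.

Step 8
Reactants: 11 (E)-5-iodo-4-methylpent-4-en-1-ol
Product: 12 (E)-5-iodo-4-methylpent-4-enal
Conditions: Dess–Martin periodinane, NaHCO3, CH2Cl2, 0 °C → rt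
Reagents that add atoms: none
Why: Dess–Martin oxidation of the primary alcohol under buffered conditions that leave the vinyl iodide untouched.

Step 9
Reactants: 13 3-chloropropanoyl chloride
Product: 14 3-chloro-N-methoxy-N-methylpropanamide
Conditions: MeNH(OMe)·HCl, pyridine, CH2Cl2, 0 °C
Reagents that add atoms: N,O-dimethylhydroxylamine hydrochloride, CNOC.Cl
Why: Weinreb amide formation by N-acylation; the weak base pyridine at 0 °C should avoid loss of HCl to the acrylamide.

Step 10
Reactants: 14 3-chloro-N-methoxy-N-methylpropanamide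
Product: 15 1-chloro-4-methylpent-4-en-3-one
Conditions: isopropenylmagnesium bromide, THF, −78 → −20 °C; cold aq. NH4Cl quench
Reagents that add atoms: isopropenylmagnesium bromide, C=C(C)[Mg]Br
Why: Weinreb ketone synthesis: the chelated tetrahedral magnesium intermediate stops at the ketone stage, and the low temperature and cold quench should keep the β-chloro ketone from eliminating.

Step 11
Reactants: 15 1-chloro-4-methylpent-4-en-3-one
Product: 16 (R)-1-chloro-4-methylpent-4-en-3-ol
Conditions: (S)-Me-CBS (0.2 equiv), catecholborane, toluene, −78 °C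
Reagents that add atoms: none
Why: Corey–Bakshi–Shibata reduction: the ketone binds the (S)-oxazaborolidine with the α-branched isopropenyl group as the large substituent, so hydride should go to the face that gives the (R)-carbinol (C14'), by analogy with acetophenone giving the (R)-alcohol; catecholborane at −78 °C avoids hydroboration of the alkene.

Step 12
Reactants: 16 (R)-1-chloro-4-methylpent-4-en-3-ol
Product: 17 (R)-tert-butyl[(5-chloro-2-methylpent-1-en-3-yl)oxy]dimethylsilane
Conditions: TBSCl, imidazole, DMF, rt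
Reagents that add atoms: tert-butyldimethylsilyl chloride, CC(C)(C)[Si](C)(C)Cl
Why: Silylation of the secondary allylic alcohol, which makes the allylic oxygen non-ionisable for steps 14–16.

Step 13
Reactants: 17 (R)-tert-butyl[(5-chloro-2-methylpent-1-en-3-yl)oxy]dimethylsilane
Product: 18 (R)-tert-butyl[(5-iodo-2-methylpent-1-en-3-yl)oxy]dimethylsilane
Conditions: NaI, acetone, reflux
Reagents that add atoms: sodium iodide, [Na+].[I-]
Why: Finkelstein halide exchange driven by precipitation of NaCl, giving the more reactive primary iodide.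

Step 14
Reactants: 18 (R)-tert-butyl[(5-iodo-2-methylpent-1-en-3-yl)oxy]dimethylsilane; 19 methyl 2-[bis(2,2,2-trifluoroethoxy)phosphoryl]acetate
Product: 20 methyl (5R)-2-[bis(2,2,2-trifluoroethoxy)phosphoryl]-5-[(tert-butyldimethylsilyl)oxy]-6-methylhept-6-enoate (both C2 epimers)
Conditions: 19, NaH, DMF, 0 °C; then 18, 50 °C
Reagents that add atoms: none
Why: SN2 C-alkylation of the sodium salt of the Still–Gennari phosphonoacetate with a primary iodide; the C2 epimers are of no consequence because C2 becomes sp2 in step 15.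

Step 15
Reactants: 20 methyl (5R)-2-[bis(2,2,2-trifluoroethoxy)phosphoryl]-5-[(tert-butyldimethylsilyl)oxy]-6-methylhept-6-enoate; 12 (E)-5-iodo-4-methylpent-4-enal
Product: 21 methyl (2Z,6E)-2-[(3R)-3-[(tert-butyldimethylsilyl)oxy]-4-methylpent-4-en-1-yl]-7-iodo-6-methylhepta-2,6-dienoate
Conditions: 20, KHMDS, 18-crown-6, THF, −78 °C; then 12
Reagents that add atoms: none
Why: Still–Gennari modification of the Horner–Wadsworth–Emmons reaction: with the dissociated potassium/18-crown-6 counter-ion and the electron-poor trifluoroethyl phosphonate, elimination from the kinetically formed adduct is fast and should give the (Z)-enoate (ester cis to the new chain, 10'Z).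

Step 16
Reactants: 21 methyl (2Z,6E)-2-[(3R)-3-[(tert-butyldimethylsilyl)oxy]-4-methylpent-4-en-1-yl]-7-iodo-6-methylhepta-2,6-dienoate; 8 1,3-dioxoisoindolin-2-yl rac-3-(2,5-dimethoxy-3-methylphenyl)-2-(1-methylcyclopropyl)propanoate
Product: 24 methyl (2Z,6E,10E)-2-[(3R)-3-[(tert-butyldimethylsilyl)oxy]-4-methylpent-4-en-1-yl]-12-(2,5-dimethoxy-3-methylphenyl)-6,10-dimethyldodeca-2,6,10-trienoate, via cyclopropylcarbinyl radical 22 (not isolated), via homoallyl radical 23 (not isolated)
Conditions: NiBr2·glyme (10 mol %), 4,4'-di-tert-butyl-2,2'-bipyridine (10 mol %), Zn dust (2 equiv), DMA, rt; 8 (1.5 equiv) added slowly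
Reagents that add atoms: none
Why: Proposed new method: single-electron reduction of the redox-active ester 8 by low-valent nickel (turned over by Zn) releases phthalimide anion and CO2 and leaves the secondary cyclopropylcarbinyl radical 22, which undergoes β-scission of a ring C–C bond (strain release, orders of magnitude faster than bimolecular capture of a hindered secondary radical by nickel) to the primary homoallyl radical 23; 23 is captured by the alkenyl–Ni(II) iodide formed by oxidative addition of 21, and reductive elimination from Ni(III) forms the C5'–C6' bond with retention of the 6'E geometry. The closest known reaction type is the nickel-catalysed reductive decarboxylative cross-coupling of N-hydroxyphthalimide esters with alkenyl halides, in which cyclopropylmethyl radical clocks are known to couple after ring opening; new is the use of a 1-methylcyclopropyl-substituted secondary ester so that the opening delivers a trisubstituted alkene of defined geometry. No ring is closed (the cyclopropane is opened by radical β-scission) and no stereocentre is created: the stereocentre of 8 is erased at the radical stage, which is why racemic 8 suffices, and C14' is not involved. The 2'E geometry should be set in the bisected transition state of ring opening, in which the arylmethyl substituent on the radical carbon points away from the two ring CH2 groups and lies syn to the ring methyl group, the same preference that governs the Brady–Julia–Johnson opening of 1-methylcyclopropyl carbinols. The step needs ring opening before capture (secured by the unimolecular strain-driven scission next to a neopentyl-type radical centre) and capture of 23 by nickel in preference to Giese addition or reaction at the allylic oxygen (secured by the poor acceptor quality of the α,β-dialkyl enoate and by carrying the allylic oxygen as a non-ionisable silyl ether instead of the allylic lactone).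

Step 17
Reactants: 24 methyl (2Z,6E,10E)-2-[(3R)-3-[(tert-butyldimethylsilyl)oxy]-4-methylpent-4-en-1-yl]-12-(2,5-dimethoxy-3-methylphenyl)-6,10-dimethyldodeca-2,6,10-trienoate
Product: 26 (3Z,6R)-3-[(4E,8E)-10-(2,5-dimethoxy-3-methylphenyl)-4,8-dimethyldeca-4,8-dien-1-ylidene]-6-(prop-1-en-2-yl)oxan-2-one, via hydroxy ester 25 (not isolated)
Conditions: HF·pyridine, pyridine, THF, 0 °C → rt; then PPTS (cat.), toluene, 60 °C
Reagents that add atoms: none
Why: Fluoride cleavage of the TBS ether followed by acid-catalysed 6-exo-trig lactonisation (intramolecular transesterification) of the δ-hydroxy ester; the carbinol C–O bond is not broken, so C14' keeps its (R) configuration and the exocyclic alkene stays Z.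

Step 18
Reactants: 26 (3Z,6R)-3-[(4E,8E)-10-(2,5-dimethoxy-3-methylphenyl)-4,8-dimethyldeca-4,8-dien-1-ylidene]-6-(prop-1-en-2-yl)oxan-2-one
Product: 27 2-methyl-6-[(2E,6E,10Z)-3,7-dimethyl-10-[(6R)-2-oxo-6-(prop-1-en-2-yl)oxan-3-ylidene]deca-2,6-dien-1-yl]cyclohexa-2,5-diene-1,4-dione (target)
Conditions: (NH4)2Ce(NO3)6 (2.5 equiv), MeCN/H2O, 0 °C
Reagents that add atoms: water, O
Why: Ceric ammonium nitrate oxidative demethylation of the 1,4-dimethoxyarene (arene radical cation, attack of water, loss of methanol) should give the 1,4-benzoquinone without touching the lactone or the isolated alkenes.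

**Compound list**
1 | 4-methoxy-2-methylphenol | Cc1cc(OC)ccc1O | starting material
2 | 2-hydroxy-5-methoxy-3-methylbenzaldehyde | O=Cc1cc(OC)cc(C)c1O | intermediate
3 | 2,5-dimethoxy-3-methylbenzaldehyde | O=Cc1cc(OC)cc(C)c1OC | intermediate
4 | (2,5-dimethoxy-3-methylphenyl)methanol | OCc1cc(OC)cc(C)c1OC | intermediate
5 | 1-(bromomethyl)-2,5-dimethoxy-3-methylbenzene | BrCc1cc(OC)cc(C)c1OC | intermediate
6 | 2-(1-methylcyclopropyl)acetic acid | CC1(CC(=O)O)CC1 | starting material
7 | rac-3-(2,5-dimethoxy-3-methylphenyl)-2-(1-methylcyclopropyl)propanoic acid | COc1cc(C)c(OC)c(CC(C(=O)O)C2(C)CC2)c1 | intermediate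
8 | 1,3-dioxoisoindolin-2-yl rac-3-(2,5-dimethoxy-3-methylphenyl)-2-(1-methylcyclopropyl)propanoate | COc1cc(C)c(OC)c(CC(C(=O)ON2C(=O)c3ccccc3C2=O)C4(C)CC4)c1 | intermediate
9 | pent-4-yn-1-ol | C#CCCCO | starting material
10 | dimethyl[(1E)-5-(dimethylalumanyloxy)-2-methylpent-1-en-1-yl]alumane (alkenylalane) | C[Al](C)OCCC/C(C)=C/[Al](C)C | intermediate
11 | (E)-5-iodo-4-methylpent-4-en-1-ol | OCCC/C(C)=C/I | intermediate
12 | (E)-5-iodo-4-methylpent-4-enal | O=CCC/C(C)=C/I | intermediate
13 | 3-chloropropanoyl chloride | ClCCC(Cl)=O | starting material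
14 | 3-chloro-N-methoxy-N-methylpropanamide | ClCCC(=O)N(C)OC | intermediate
15 | 1-chloro-4-methylpent-4-en-3-one | ClCCC(=O)C(C)=C | intermediate
16 | (R)-1-chloro-4-methylpent-4-en-3-ol | ClCC[C@@H](O)C(C)=C | intermediate
17 | (R)-tert-butyl[(5-chloro-2-methylpent-1-en-3-yl)oxy]dimethylsilane | ClCC[C@@H](O[Si](C)(C)C(C)(C)C)C(C)=C | intermediate
18 | (R)-tert-butyl[(5-iodo-2-methylpent-1-en-3-yl)oxy]dimethylsilane | ICC[C@@H](O[Si](C)(C)C(C)(C)C)C(C)=C | intermediate
19 | methyl 2-[bis(2,2,2-trifluoroethoxy)phosphoryl]acetate | COC(=O)CP(=O)(OCC(F)(F)F)OCC(F)(F)F | starting material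
20 | methyl (5R)-2-[bis(2,2,2-trifluoroethoxy)phosphoryl]-5-[(tert-butyldimethylsilyl)oxy]-6-methylhept-6-enoate | COC(=O)C(CC[C@@H](O[Si](C)(C)C(C)(C)C)C(C)=C)P(=O)(OCC(F)(F)F)OCC(F)(F)F | intermediate
21 | methyl (2Z,6E)-2-[(3R)-3-[(tert-butyldimethylsilyl)oxy]-4-methylpent-4-en-1-yl]-7-iodo-6-methylhepta-2,6-dienoate | COC(=O)/C(=C\CC/C(C)=C/I)CC[C@@H](O[Si](C)(C)C(C)(C)C)C(C)=C | intermediate
22 | 2-(2,5-dimethoxy-3-methylphenyl)-1-(1-methylcyclopropyl)ethyl radical | COc1cc(C)c(OC)c(C[CH]C2(C)CC2)c1 | intermediate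
23 | (E)-5-(2,5-dimethoxy-3-methylphenyl)-3-methylpent-3-en-1-yl radical | [CH2]C/C(C)=C/Cc1cc(OC)cc(C)c1OC | intermediate
24 | methyl (2Z,6E,10E)-2-[(3R)-3-[(tert-butyldimethylsilyl)oxy]-4-methylpent-4-en-1-yl]-12-(2,5-dimethoxy-3-methylphenyl)-6,10-dimethyldodeca-2,6,10-trienoate | COC(=O)/C(=C\CC/C(C)=C/CC/C(C)=C/Cc1cc(OC)cc(C)c1OC)CC[C@@H](O[Si](C)(C)C(C)(C)C)C(C)=C | intermediate
25 | methyl (2Z,6E,10E)-12-(2,5-dimethoxy-3-methylphenyl)-2-[(3R)-3-hydroxy-4-methylpent-4-en-1-yl]-6,10-dimethyldodeca-2,6,10-trienoate | COC(=O)/C(=C\CC/C(C)=C/CC/C(C)=C/Cc1cc(OC)cc(C)c1OC)CC[C@@H](O)C(C)=C | intermediate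
26 | (3Z,6R)-3-[(4E,8E)-10-(2,5-dimethoxy-3-methylphenyl)-4,8-dimethyldeca-4,8-dien-1-ylidene]-6-(prop-1-en-2-yl)oxan-2-one | C=C(C)[C@H]1CC/C(=C/CC/C(C)=C/CC/C(C)=C/Cc2cc(OC)cc(C)c2OC)C(=O)O1 | intermediate
27 | 2-methyl-6-[(2E,6E,10Z)-3,7-dimethyl-10-[(6R)-2-oxo-6-(prop-1-en-2-yl)oxan-3-ylidene]deca-2,6-dien-1-yl]cyclohexa-2,5-diene-1,4-dione | C=C(C)[C@H]1CC/C(=C/CC/C(C)=C/CC/C(C)=C/CC2=CC(=O)C=C(C)C2=O)C(=O)O1 | target

**Count**
Total steps: 18. Longest linear sequence: 10 steps (steps 9–18, from 3-chloropropanoyl chloride).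

**Steps most likely to fail**

Step 16 (Proposed new method). What may go wrong: erosion of the 2'E geometry if the cyclopropylcarbinyl ring opening is poorly face-selective or reversible on the time scale of nickel capture; capture of the unopened radical; homocoupling of the alkenyl iodide. The fallback uses known chemistry, sets out from bromide 5 and returns at 24:
- Bromide 5 is converted with Mg, ZnCl2 and LiCl in THF into (2,5-dimethoxy-3-methylbenzyl)zinc chloride F1, which is added to commercial 1-methylcyclopropane-1-carbaldehyde to give 2-(2,5-dimethoxy-3-methylphenyl)-1-(1-methylcyclopropyl)ethan-1-ol F2.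
- Brady–Julia–Johnson homoallylic rearrangement (PBr3, LiBr, 2,4,6-collidine, Et2O, −30 °C, then ZnBr2, Et2O, 0 °C) passes through 1-[2-bromo-2-(1-methylcyclopropyl)ethyl]-2,5-dimethoxy-3-methylbenzene F3 to (E)-1-(5-bromo-3-methylpent-2-en-1-yl)-2,5-dimethoxy-3-methylbenzene F4, with the 2'E geometry set under the established polar control.
- Zinc insertion (Zn dust, LiCl, THF, 50 °C) gives [(E)-5-(2,5-dimethoxy-3-methylphenyl)-3-methylpent-3-en-1-yl]zinc bromide F5, and Negishi alkyl–alkenyl coupling with 21 (Pd(dppf)Cl2, THF, 40 °C) gives 24.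

Step 14. What may go wrong: sluggish SN2 C-alkylation of the stabilised phosphonate anion, with competing dialkylation and exchange of the trifluoroethyl esters. The fallback forms the same C–C bond by conjugate addition instead; it sets out from 15 and 19 and returns at 20:
- Cs2CO3 in MeCN at 0 °C unmasks 15 to 2-methylpenta-1,4-dien-3-one F6, which is trapped in the flask by the anion of 19 (used in excess) at the unsubstituted vinyl terminus to give methyl 2-[bis(2,2,2-trifluoroethoxy)phosphoryl]-6-methyl-5-oxohept-6-enoate F7.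
- CBS reduction as in step 11 gives methyl (5R)-2-[bis(2,2,2-trifluoroethoxy)phosphoryl]-5-hydroxy-6-methylhept-6-enoate F8, and immediate silylation (TBSCl, imidazole) gives 20.

Step 17. What may go wrong: incomplete ring closure of the hindered conjugated methyl ester, and acid-promoted Z→E isomerisation or ionisation of the freed allylic alcohol. The fallback activates the acid instead of relying on transesterification; it sets out from 24 and returns at 26:
- Saponification (LiOH, THF/MeOH/H2O, 40 °C) gives (2Z,6E,10E)-2-[(3R)-3-[(tert-butyldimethylsilyl)oxy]-4-methylpent-4-en-1-yl]-12-(2,5-dimethoxy-3-methylphenyl)-6,10-dimethyldodeca-2,6,10-trienoic acid F9.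
- TBAF in THF gives (2Z,6E,10E)-12-(2,5-dimethoxy-3-methylphenyl)-2-[(3R)-3-hydroxy-4-methylpent-4-en-1-yl]-6,10-dimethyldodeca-2,6,10-trienoic acid F10.
- Carbodiimide lactonisation (EDC·HCl, DMAP, CH2Cl2, rt), with retention at C14', gives 26.

Further compounds
F1 | step 16 | (2,5-dimethoxy-3-methylbenzyl)zinc chloride | Cl[Zn]Cc1cc(OC)cc(C)c1OC
F2 | step 16 | 2-(2,5-dimethoxy-3-methylphenyl)-1-(1-methylcyclopropyl)ethan-1-ol | COc1cc(C)c(OC)c(CC(O)C2(C)CC2)c1
F3 | step 16 | 1-[2-bromo-2-(1-methylcyclopropyl)ethyl]-2,5-dimethoxy-3-methylbenzene | COc1cc(C)c(OC)c(CC(Br)C2(C)CC2)c1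
F4 | step 16 | (E)-1-(5-bromo-3-methylpent-2-en-1-yl)-2,5-dimethoxy-3-methylbenzene | BrCC/C(C)=C/Cc1cc(OC)cc(C)c1OC
F5 | step 16 | [(E)-5-(2,5-dimethoxy-3-methylphenyl)-3-methylpent-3-en-1-yl]zinc bromide | Br[Zn]CC/C(C)=C/Cc1cc(OC)cc(C)c1OC
F6 | step 14 | 2-methylpenta-1,4-dien-3-one | C=CC(=O)C(C)=C
F7 | step 14 | methyl 2-[bis(2,2,2-trifluoroethoxy)phosphoryl]-6-methyl-5-oxohept-6-enoate | COC(=O)C(CCC(=O)C(C)=C)P(=O)(OCC(F)(F)F)OCC(F)(F)F
F8 | step 14 | methyl (5R)-2-[bis(2,2,2-trifluoroethoxy)phosphoryl]-5-hydroxy-6-methylhept-6-enoate | COC(=O)C(CC[C@@H](O)C(C)=C)P(=O)(OCC(F)(F)F)OCC(F)(F)F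
F9 | step 17 | (2Z,6E,10E)-2-[(3R)-3-[(tert-butyldimethylsilyl)oxy]-4-methylpent-4-en-1-yl]-12-(2,5-dimethoxy-3-methylphenyl)-6,10-dimethyldodeca-2,6,10-trienoic acid | OC(=O)/C(=C\CC/C(C)=C/CC/C(C)=C/Cc1cc(OC)cc(C)c1OC)CC[C@@H](O[Si](C)(C)C(C)(C)C)C(C)=C
F10 | step 17 | (2Z,6E,10E)-12-(2,5-dimethoxy-3-methylphenyl)-2-[(3R)-3-hydroxy-4-methylpent-4-en-1-yl]-6,10-dimethyldodeca-2,6,10-trienoic acid | OC(=O)/C(=C\CC/C(C)=C/CC/C(C)=C/Cc1cc(OC)cc(C)c1OC)CC[C@@H](O)C(C)=C
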